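Wednesday's flask holds 2.00 equivalents of nucleophile per electrophile and Sunday's 4.00, and on that ratio two chemists part.

| setting | elm | birch | oak | Wednesday's | Sunday's |
|---|---|---|---|---|---|
| electrophile | 0.050 M | 0.050 M | 0.050 M | 0.050 M | 0.050 M |
| nucleophile | 0.089 M (fed, over 3.0 h) | 0.13 M (fed, over 3.0 h) | 0.18 M (fed, over 3.0 h) | 0.100 M (fed, over 3.0 h) | 0.200 M (fed, over 3.0 h) |
| gas | 3.1 mM (held) | 3.1 mM (held) | 3.1 mM (held) | 3.1 mM (held) | 3.1 mM (held) |
| remark | run made earlier | run made earlier | run made earlier |  |  |
| time |  |  |  | 8.0 h | 8.0 h |

- elm (time / h: electrophile / %, target / %): 0.500: 99.8, 0.1; 1.33: 97.9, 1.2; 2.50: 96.7, 3.1; 4.00: 91.4, 7.9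
- birch (time / h: electrophile / %, target / %): 0.333: 100.3, 0; 0.667: 99.5, 0.2; 1.50: 97.3, 1.7; 4.00: 88.1, 11.8
- oak (time / h: electrophile / %, target / %): 1.00: 97.4, 1.6; 2.00: 94.7, 5.0; 3.00: 89.8, 9.9; 4.00: 83.3, 16.2

(each reading ± 0.5 percentage points)

- amounts and yields of target count crystals too
- given per volume of solution although it is solid: crystals
- at the start none of free base is dissolved
- the earlier runs were read with a standard deviation of 0.5 percentage points
- on the list of suspects stand: electrophile + nucleophile -> acid set free + target; nucleophile + acid set free <-> protonated nucleophile; acid set free + free base <-> salt of the base; crystals <-> target; acid set free -> by-product carried off; gas <-> free base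

* part of the electrophile that has reacted at the end, Wednesday's
* part of the electrophile that has reacted at the end, Sunday's
* what raising the concentration of nucleophile from its lowest to its highest value here does to the part of the electrophile that has reacted (changes below 5 percentage points count as none) (no change / it falls / it rises)

The first chemist asks for the end state. Electrophile is the limiting reagent in both flasks, and even if acid set free took a second nucleophile per turnover as protonated nucleophile, Wednesday's charge covers 100 % of the electrophile. So she expects full conversion in both flasks and no change with the charge.

The second chemist asks how fast that end is approached. With nucleophile in excess, the electrophile decays pseudo-first-order, so its logarithm follows the integral of [nucleophile] over time. Once a steady feed has ended, and with the charge taken as unspent, that integral is charge × (time − half the dosing time). The oak run, with 83.3 % electrophile at 4.00 h, then reads a rate constant of 0.406 M⁻¹ h⁻¹; the elm and birch runs read 0.404 M⁻¹ h⁻¹ and 0.390 M⁻¹ h⁻¹.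

His exposure number, the rate constant times that integral, is 0.264 for Wednesday's and 0.528 for Sunday's, twice as much. The part reacted is one minus the exponential of minus that number, so I reckon 23.2 % and 41.0 %. A gap of 18 percentage points exceeds the margin. These figures hold the whole charge, though each turnover spends a nucleophile, so I take them as slightly high. Wednesday's electrophile half-life at whole charge, 17.1 h, is longer than the 8.0 h allowed, so the exposure number, and not the ceiling, gives the answer at that time.

The forecast gives 22 % for Wednesday's and 39 % for Sunday's, lower than my figures, and for the part reacted as the charge goes up it says it rises, in its words “Conversion rises with nucleophile”.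

The flask gives 21.7 % for Wednesday's and 38.8 % for Sunday's: it rises, by 17 points.

    electrophile + nucleophile → acid set free + target (k = 0.400 M⁻¹ h⁻¹)
    nucleophile + acid set free ⇌ protonated nucleophile, settled at all times (K = 370 M⁻¹)
    acid set free + free base ⇌ salt of the base, settled at all times (K = 2.80 × 10⁶ M⁻¹)
    crystals ⇌ target, rate k4*(cs4 - [target]) while solid is left; crystals form when [target] > cs4 (solubility = 20.0 mM, k = 2.00 h⁻¹)
    acid set free → by-product carried off (k = 0.320 h⁻¹)
    gas ⇌ free base, rate k6*(csat - [free base]) (kL = 75.0 h⁻¹)

Neither flask is at rest at 8.0 h. Left for 80.0 h, Wednesday's reaches 88.4 % and Sunday's 99.3 %, so at that time the first chemist's full conversion nearly describes Sunday's flask. At 8.00 h Wednesday's still has 89 % of its nucleophile free, with 4.13 × 10⁻⁵ M protonated nucleophile against 0.0108 M salt of the base, and the pairing of nucleophile with acid set free does not move its answer.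

For a flask like Wednesday's but with 0.40 M of nucleophile, scaling the exposure number by the charge gives 1.06, hence 65.2 % reacted. That flask gives 62.8 %.

The runs stem from a simulated flask for an exercise; scatter was added.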